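Wednesday's run was the very flask asked about, followed so far, so I reckoned from its own readings.

| setting | Wednesday's | flask |
|---|---|---|
| starting material | 10 mM | 10 mM |
| gas phase | 0.40 mM (held) | 0.40 mM (held) |
| remark | the very flask that is asked about, followed so far |  |
| time |  | 30 min |

Wednesday's run (percent of the starting material charged)

| time / min | target / % | starting material / % |
|---|---|---|
| 0.667 | 1.5 | 98.6 |
| 1.00 | 2.1 | 97.7 |
| 1.50 | 3.5 | 96.2 |
| 2.50 | 5.5 | 94.0 |
| 4.00 | 8.2 | 91.1 |
| 6.00 | 13.1 | 87.0 |
| 10.0 | 20.1 | 79.1 |

(scatter of a reading: 0.3 percentage points)

- at the start none of the gas phase is in solution

- west: doubling the transfer coefficient of the gas phase, all else as stated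
- south-east: doubling the saturation concentration of gas phase, all else as stated

- target at 30 min, in percent of the starting material charged
- the change that raises the amount of target at 30 min, in percent of the starting material charged most ("none" if none brings more than 2 percentage points) (west / south-east / none)
- amount of target at 30 min, in percent of the starting material charged, after west

I reckoned in two rounds. In the first, I let starting material fall with a pseudo-first-order constant k, read from the last reading as 0.0234 min⁻¹, and I counted what it lost as target. In the second, I put that curve back in. I assumed that target leaks away in proportion to its amount, so the loss grows with the area under the curve, which by 30 min is 7.79 times its area at 10.0 min.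

Which reading mattered? One standard deviation in the last starting-material reading moved the first round by 0.56 percentage points. The last reading's gap, the charge minus starting material and target, scattered by 0.42 points, which moved the reckoned loss by 3.3 points, more than the first round moved. So the gap mattered.

The gap was 0.8 points. Divided by the first-round area, it gave the leak constant L = 0.00737 min⁻¹. The first round gave 50.5 % and the reckoned loss was 6.2 points, so I expected 44.3 % of target, give or take the 3.3 points from the gap's scatter. I made no reckoning of the two changes.

The forecast said 50 % of target, south-east as the best change and 51 % after west, and it held that “the mass balance closes within noise”.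

The flask gave 44.3 % of target. After west it gave 44.5 %, a gain of 0.23 points, and south-east gained 21 points, so the choice was south-east.

    target ⇌ isomer of the product (K = 1.20, k = 1.50 × 10⁻⁴ s⁻¹)
    starting material + dissolved gas → target (k = 1.00 M⁻¹ s⁻¹)
    dissolved gas ⇌ dormant form (K = 76.0, k = 7.20 × 10⁻⁴ s⁻¹)
    gas phase ⇌ dissolved gas, rate k4*(csat - [dissolved gas]) (kL = 0.530 s⁻¹)

At 30.0 min the flask held 6.46 % of isomer of the product, against my reckoned loss of 6.2 points. I took the same k and L to the neighbouring flask, read at 50 min. Its first round gave 69.0 %, its loss was 15 points, and so its target came to 54.0 %. That neighbouring flask held 55.4 % of target and 14.1 % of isomer of the product.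

All runs stem from a simulated flask with constants of no real substance, noise included.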